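**Retrosynthetic overview**
1. The target is epicatechin-(4β→6)-epiafzelechin-(4β→8)-epicatechin-(4β→6)-epicatechin (units 1 to 4). The last C–C bond made is C4 (unit 2)–C8 (unit 3), by Lewis-acid union of the halogen-capped dimers 40 (units 1–2) and 27 (units 3–4), followed by one hydrogenolysis.
2. The strategy rests on unit 4: its C4 is a CH2, and its ring A (C4a, C5 to C8, C8a with O1, O5, O7) is a phloroglucinol ring symmetric about the O1···C6 axis, with C6 bonded to C4 of unit 3. Ring C of unit 4 is therefore closed at C3–C4 by ring-closing metathesis between a vinyl group on C4a and the vinyl group of an O1 (S)-1-arylallyl ether that already holds C2.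
3. The diene 18 comes from the symmetric phenol 10 by ortho-formylation, methylenation, conversion into the lithium aryloxide 17 and iridium-catalysed branched allylic etherification. Phenol 10 comes from the C4 cation of bromine-capped epicatechin 5 and phloroglucinol, whose three carbons are identical, so the 4β→6 bond needs no regiochemical choice.
4. After ring closure, hydroboration–oxidation gives the 2,3-trans alcohol and oxidation then LiB(sec-Bu)3H gives 2,3-cis. The same sequence from aryloxide 17 with the 4-benzyloxyphenyl carbonate 31 builds unit 2, whose C4 methylene is then oxidised with DDQ.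
5. Ring order: the rings of units 1 and 3 come from (−)-epicatechin; ring C of unit 4 is closed in step 16 and ring C of unit 2 in step 27. Caps (Br on C8 of units 1 and 2, Cl on C8 of unit 4) and Br–Li exchange at C8 of unit 3 steer the final coupling.

Key step: step 16

**Remarks**
- Units are numbered 1 to 4 from the top: C4 (unit 1)→C6 (unit 2), C4 (unit 2)→C8 (unit 3), C4 (unit 3)→C6 (unit 4).
- Bn = benzyl. BrEC = 8-bromo-3,5,7,3′,4′-penta-O-benzylepicatechin-4β-yl: the (2R,3R) flavan with benzyl ethers on O3, O5, O7, O3′ and O4′, bromine on C8, and the free valence on C4 trans to O3.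
- Assumption: the (Sa,Sc,Sc) phosphoramidite is taken to give the (S) allylic ether. The sense is to be checked on the model 3,5-dibenzyloxy-2-vinylphenol, whose ether, carried through the same ring closure, hydroboration, oxidation and reduction, ends at compound 2. The (Ra,Rc,Rc) ligand is used instead if the sense is opposite.
- Free 3,5-dibenzyloxyphenol or its silyl ether is avoided as the nucleophile in step 5, because the hindered flavanyl cation is expected to attack ortho to the oxygen and give the wrong (4→8) connectivity. Phloroglucinol removes the choice.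
- The lithium aryloxide 17 is made once, freed from solvent and amine, and divided between the two allylic etherifications (steps 15 and 26).

**Route**

Step 1
Reactants: 1 (−)-epicatechin
Product: 2 5,7,3′,4′-tetra-O-benzylepicatechin
Conditions: BnBr (4.4 equiv), K2CO3, DMF, 0 °C → rt
Reagents that add atoms: benzyl bromide, BrCc1ccccc1
Why: Williamson etherification with a carbonate base alkylates the four phenols and leaves the much less acidic secondary 3-OH free; no stereocentre is touched.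

Step 2
Reactants: 2 5,7,3′,4′-tetra-O-benzylepicatechin
Product: 3 3,5,7,3′,4′-penta-O-benzylepicatechin
Conditions: NaH, BnBr, n-Bu4NI (cat.), DMF, 0 °C → rt
Reagents that add atoms: benzyl bromide, BrCc1ccccc1
Why: Williamson etherification of the sodium alkoxide masks O3 as a benzyl ether that outlasts the later alcohol oxidations and leaves with the other benzyl groups at the end.

Step 3
Reactants: 3 3,5,7,3′,4′-penta-O-benzylepicatechin
Product: 4 3,5,7,3′,4′-penta-O-benzyl-4β-(2-ethoxyethoxy)epicatechin (3,4-trans)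
Conditions: DDQ (2 equiv), 2-ethoxyethanol (5 equiv), CH2Cl2, rt
Reagents that add atoms: 2-ethoxyethanol, CCOCCO
Why: Benzylic oxidation by DDQ (hydride abstraction from C4 to the cation stabilised by O1, O5 and O7) followed by capture of the alcohol on the face opposite the 3-benzyloxy group should give the 4β ether.

Step 4
Reactants: 4 3,5,7,3′,4′-penta-O-benzyl-4β-(2-ethoxyethoxy)epicatechin
Product: 5 8-bromo-3,5,7,3′,4′-penta-O-benzyl-4β-(2-ethoxyethoxy)epicatechin
Conditions: NBS (1.05 equiv), CH2Cl2, −78 → 0 °C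
Reagents that add atoms: N-bromosuccinimide, O=C1CCC(=O)N1Br
Why: Electrophilic aromatic bromination takes C8, the ring A position flanked by O1 and O7, and so caps the only strongly nucleophilic carbon before the C4 cation is generated in step 5.

Step 5
Reactants: 5 8-bromo-3,5,7,3′,4′-penta-O-benzyl-4β-(2-ethoxyethoxy)epicatechin; 6 phloroglucinol (5 equiv)
Product: 7 2-(BrEC)benzene-1,3,5-triol
Conditions: BF3·OEt2 (0.5 equiv), THF–CH2Cl2 (1:2), −40 → 0 °C
Reagents that add atoms: none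
Why: Friedel–Crafts alkylation in which the Lewis acid ionises the C4 ether and the cation is taken by phloroglucinol, whose three ring carbons are identical so only one constitution can form; attack anti to the 3-benzyloxy group sets the 4β (3,4-trans) configuration.

Step 6
Reactants: 7 2-(BrEC)benzene-1,3,5-triol
Product: 8 2-(BrEC)-5-(triisopropylsilyloxy)benzene-1,3-diol
Conditions: i-Pr3SiCl (1.05 equiv), imidazole, DMF, 0 °C
Reagents that add atoms: chlorotriisopropylsilane, CC(C)[Si](Cl)(C(C)C)C(C)C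
Why: Sterically governed silylation: the hydroxyl para to the flavanyl group has two ring hydrogens as neighbours whereas the other two lie next to the bulky C4 substituent, so the hindered chlorosilane should take the para oxygen, the future O1.

Step 7
Reactants: 8 2-(BrEC)-5-(triisopropylsilyloxy)benzene-1,3-diol
Product: 9 1,3-dibenzyloxy-2-(BrEC)-5-(triisopropylsilyloxy)benzene
Conditions: BnBr (3 equiv), K2CO3, DMF, rt
Reagents that add atoms: benzyl bromide, BrCc1ccccc1
Why: Williamson etherification of the two remaining phenols (future O5 and O7); a triisopropylsilyl aryl ether should withstand carbonate in dry DMF at room temperature.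

Step 8
Reactants: 9 1,3-dibenzyloxy-2-(BrEC)-5-(triisopropylsilyloxy)benzene
Product: 10 3,5-dibenzyloxy-4-(BrEC)phenol
Conditions: n-Bu4NF, AcOH, THF, 0 °C
Reagents that add atoms: none
Why: Fluoride cleavage of the aryl silyl ether, buffered with acetic acid, frees the single phenol; the ring is now symmetric about the axis through the hydroxyl oxygen and the carbon that bears the flavanyl group.

Step 9
Reactants: 10 3,5-dibenzyloxy-4-(BrEC)phenol
Product: 11 4,6-dibenzyloxy-5-(BrEC)-2-hydroxybenzaldehyde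
Conditions: MgCl2, Et3N, (CH2O)n, THF, 65 °C
Reagents that add atoms: paraformaldehyde (as formaldehyde), C=O
Why: Magnesium-mediated ortho-formylation of a phenol: the magnesium phenoxide delivers formaldehyde to the ortho carbon and a second formaldehyde oxidises the benzylic alkoxide; the two ortho carbons are equivalent by symmetry and the first formyl group deactivates the ring towards a second.

Step 10
Reactants: 11 4,6-dibenzyloxy-5-(BrEC)-2-hydroxybenzaldehyde
Product: 12 3,5-dibenzyloxy-4-(BrEC)-2-vinylphenol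
Conditions: Ph3PCH3Br (3.5 equiv), KOt-Bu (3.3 equiv), THF, 0 °C → rt; used without storage
Reagents that add atoms: methyltriphenylphosphonium bromide, C[P+](c1ccccc1)(c2ccccc2)c3ccccc3.[Br-]
Why: Wittig methylenation; one equivalent of base goes to the phenol and the excess unstabilised ylide should still convert the phenoxide aldehyde into the styrene whose inner carbon becomes C4.

Step 11
Reactants: 13 3,4-dibenzyloxybenzaldehyde
Product: 14 ethyl (E)-3-(3,4-dibenzyloxyphenyl)acrylate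
Conditions: Ph3P=CHCO2Et, toluene, 80 °C
Reagents that add atoms: ethyl (triphenylphosphoranylidene)acetate, CCOC(=O)C=P(c1ccccc1)(c1ccccc1)c1ccccc1
Why: Wittig olefination with a stabilised ylide gives the (E)-cinnamate.

Step 12
Reactants: 14 ethyl (E)-3-(3,4-dibenzyloxyphenyl)acrylate
Product: 15 (E)-3-(3,4-dibenzyloxyphenyl)prop-2-en-1-ol
Conditions: i-Bu2AlH (2.5 equiv), CH2Cl2, −78 °C; aq. potassium sodium tartrate
Reagents that add atoms: none
Why: 1,2-Reduction of the conjugated ester by the aluminium hydride gives the allylic alcohol with the (E) double bond intact.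

Step 13
Reactants: 15 (E)-3-(3,4-dibenzyloxyphenyl)prop-2-en-1-ol
Product: 16 (E)-3-(3,4-dibenzyloxyphenyl)allyl methyl carbonate
Conditions: ClCO2Me, pyridine, CH2Cl2, 0 °C
Reagents that add atoms: methyl chloroformate, COC(=O)Cl
Why: Acylation of the primary alcohol gives the linear carbonate, the leaving group that the iridium catalyst ionises with loss of CO2 and methoxide.

Step 14
Reactants: 12 3,5-dibenzyloxy-4-(BrEC)-2-vinylphenol
Product: 17 lithium 3,5-dibenzyloxy-4-(BrEC)-2-vinylphenoxide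
Conditions: LiN(SiMe3)2 (1.0 equiv), THF, 0 °C; volatiles removed in vacuo; solid kept under Ar at −20 °C and used within a day
Reagents that add atoms: lithium bis(trimethylsilyl)amide, [Li]N([Si](C)(C)C)[Si](C)(C)C
Why: Acid–base deprotonation of the phenol by the much more basic silylamide is complete, and the only other product, hexamethyldisilazane, leaves with the solvent, so a single batch of aryloxide free of other bases can be divided between steps 15 and 26; the phenoxide form should also protect the ortho-vinylphenol from acid-induced oligomerisation.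

Step 15
Reactants: 17 lithium 3,5-dibenzyloxy-4-(BrEC)-2-vinylphenoxide; 16 (E)-3-(3,4-dibenzyloxyphenyl)allyl methyl carbonate (1.2 equiv)
Product: 18 (S)-1-(3,4-dibenzyloxyphenyl)allyl 3,5-dibenzyloxy-4-(BrEC)-2-vinylphenyl ether
Conditions: [Ir(cod)Cl]2 (2 mol %), (Sa,Sc,Sc)-O,O′-(1,1′-binaphthyl-2,2′-diyl)-N,N-bis(1-phenylethyl)phosphoramidite (4 mol %), THF, 40 °C
Reagents that add atoms: none
Why: Iridium-catalysed asymmetric allylic etherification: the iridium phosphoramidite ionises the carbonate to an allyl complex and the aryloxide attacks its aryl-substituted terminus from outside the metal, so the branched ether forms and the chiral ligand sets the (S) C–O stereocentre that becomes C2 of unit 4.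

Step 16
Reactants: 18 (S)-1-(3,4-dibenzyloxyphenyl)allyl 3,5-dibenzyloxy-4-(BrEC)-2-vinylphenyl ether
Product: 19 BrEC-(4β→6)-(2S)-5,7,3′,4′-tetrabenzyloxyflav-3-ene
Conditions: second-generation Grubbs catalyst (H2IMes)(PCy3)Cl2Ru=CHPh (5 mol %), CH2Cl2 (0.01 M), 25 °C, Ar
Reagents that add atoms: none
Why: Ring-closing olefin metathesis: the ruthenium benzylidene exchanges onto the unhindered terminal vinyl group of the allylic ether, the new alkylidene adds across the ortho styrenyl vinyl group through a ruthenacyclobutane, and cycloreversion releases ethene and forms C3=C4. The closest known reaction type is the ring-closing metathesis of 2-vinylaryl allyl ethers to 2H-chromenes. Ring C of unit 4 closes as a six-membered ring with the new alkene inside it (O1–C2–C3=C4–C4a–C8a), the ortho placing of the two alkene arms on the arene bringing them together. No stereocentre forms; C2, set in step 15, lies outside the bonds that change and keeps the aryl orientation of epicatechin (descriptor 2S in the flavene). The step needs ring closure to outrun intermolecular metathesis, migration of the allyl ether double bond and Claisen rearrangement to the free ortho carbon (future C8): high dilution, two monosubstituted alkenes and ambient temperature should secure this, and the aryl bromide, the benzyl ethers and the 4β-aryl bond of unit 3 are inert to the catalyst.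

Step 17
Reactants: 19 BrEC-(4β→6)-(2S)-5,7,3′,4′-tetrabenzyloxyflav-3-ene
Product: 21 BrEC-(4β→6)-5,7,3′,4′-tetra-O-benzylcatechin (unit 4 2R,3S; 2,3-trans), via C3 alkylborane 20 (not isolated)
Conditions: BH3·THF (3 equiv), THF, 0 °C → rt; then NaOH, H2O2, H2O, 0 °C → rt
Reagents that add atoms: hydrogen peroxide, OO
Why: Hydroboration–oxidation: boron adds to C3, away from the aryl-conjugated C4 and next to the inductively withdrawing C2–O bond, on the face opposite the C2 aryl group, and oxidation with retention gives the 2,3-trans alcohol.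

Step 18
Reactants: 21 BrEC-(4β→6)-5,7,3′,4′-tetra-O-benzylcatechin
Product: 22 BrEC-(4β→6)-(2R)-5,7,3′,4′-tetrabenzyloxyflavan-3-one
Conditions: Dess–Martin periodinane (1.5 equiv), CH2Cl2, rt
Reagents that add atoms: none
Why: Dess–Martin oxidation of the secondary alcohol under near-neutral conditions gives the ketone without enolisation towards C2, so the C2 configuration should be kept.

Step 19
Reactants: 22 BrEC-(4β→6)-(2R)-5,7,3′,4′-tetrabenzyloxyflavan-3-one
Product: 23 BrEC-(4β→6)-5,7,3′,4′-tetra-O-benzylepicatechin (unit 4 2R,3R; 2,3-cis)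
Conditions: LiB(sec-Bu)3H (1.5 equiv), LiBr, THF, −78 °C; then H2O
Reagents that add atoms: none
Why: Diastereoselective ketone reduction by a bulky borohydride: hydride comes from the face opposite the C2 aryl group and leaves the hydroxyl cis to it.

Step 20
Reactants: 23 BrEC-(4β→6)-5,7,3′,4′-tetra-O-benzylepicatechin
Product: 24 BrEC-(4β→6)-3,5,7,3′,4′-penta-O-benzylepicatechin
Conditions: NaH, BnBr, n-Bu4NI (cat.), DMF, 0 °C → rt
Reagents that add atoms: benzyl bromide, BrCc1ccccc1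
Why: Williamson etherification of the new secondary alcohol, so that the dimer bears only benzyl ethers during lithiation and coupling.

Step 21
Reactants: 24 BrEC-(4β→6)-3,5,7,3′,4′-penta-O-benzylepicatechin
Product: 25 BrEC-(4β→6)-8-chloro-3,5,7,3′,4′-penta-O-benzylepicatechin
Conditions: NCS (1.1 equiv), CH2Cl2–MeCN, 0 °C → rt
Reagents that add atoms: N-chlorosuccinimide, O=C1CCC(=O)N1Cl
Why: Electrophilic aromatic chlorination at C8 of unit 4, the only open position flanked by O1 and O7 (C8 of unit 3 holds bromine and C6 of unit 3 lies between two benzyloxy groups), puts on a cap that n-BuLi does not touch.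

Step 22
Reactants: 25 BrEC-(4β→6)-8-chloro-3,5,7,3′,4′-penta-O-benzylepicatechin
Product: 27 3,5,7,3′,4′-penta-O-benzylepicatechin-(4β→6)-8-chloro-3,5,7,3′,4′-penta-O-benzylepicatechin, via C8 aryllithium 26 (not isolated)
Conditions: n-BuLi (1.2 equiv), THF, −78 °C, 15 min; then H2O
Reagents that add atoms: none
Why: Bromine–lithium exchange is selective for the aryl bromide over the aryl chloride at −78 °C, and protonation frees C8 of unit 3, now the only strongly nucleophilic carbon of the dimer.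

Step 23
Reactants: 28 4-benzyloxybenzaldehyde
Product: 29 ethyl (E)-3-(4-benzyloxyphenyl)acrylate
Conditions: Ph3P=CHCO2Et, toluene, 80 °C
Reagents that add atoms: ethyl (triphenylphosphoranylidene)acetate, CCOC(=O)C=P(c1ccccc1)(c1ccccc1)c1ccccc1
Why: Wittig olefination with a stabilised ylide gives the (E)-cinnamate.

Step 24
Reactants: 29 ethyl (E)-3-(4-benzyloxyphenyl)acrylate
Product: 30 (E)-3-(4-benzyloxyphenyl)prop-2-en-1-ol
Conditions: i-Bu2AlH (2.5 equiv), CH2Cl2, −78 °C; aq. potassium sodium tartrate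
Reagents that add atoms: none
Why: 1,2-Reduction of the conjugated ester by the aluminium hydride gives the (E) allylic alcohol.

Step 25
Reactants: 30 (E)-3-(4-benzyloxyphenyl)prop-2-en-1-ol
Product: 31 (E)-3-(4-benzyloxyphenyl)allyl methyl carbonate
Conditions: ClCO2Me, pyridine, CH2Cl2, 0 °C
Reagents that add atoms: methyl chloroformate, COC(=O)Cl
Why: Acylation of the primary alcohol gives the linear carbonate for the allylic etherification.

Step 26
Reactants: 17 lithium 3,5-dibenzyloxy-4-(BrEC)-2-vinylphenoxide; 31 (E)-3-(4-benzyloxyphenyl)allyl methyl carbonate (1.2 equiv)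
Product: 32 (S)-1-(4-benzyloxyphenyl)allyl 3,5-dibenzyloxy-4-(BrEC)-2-vinylphenyl ether
Conditions: [Ir(cod)Cl]2 (2 mol %), (Sa,Sc,Sc)-O,O′-(1,1′-binaphthyl-2,2′-diyl)-N,N-bis(1-phenylethyl)phosphoramidite (4 mol %), THF, 40 °C
Reagents that add atoms: none
Why: Iridium-catalysed asymmetric allylic etherification as in step 15, run on the second portion of aryloxide 17; the same ligand sets the (S) C–O stereocentre that becomes C2 of unit 2.

Step 27
Reactants: 32 (S)-1-(4-benzyloxyphenyl)allyl 3,5-dibenzyloxy-4-(BrEC)-2-vinylphenyl ether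
Product: 33 BrEC-(4β→6)-(2S)-5,7,4′-tribenzyloxyflav-3-ene
Conditions: second-generation Grubbs catalyst (H2IMes)(PCy3)Cl2Ru=CHPh (5 mol %), CH2Cl2 (0.01 M), 25 °C, Ar
Reagents that add atoms: none
Why: Ring-closing olefin metathesis of the two vinyl groups, as in step 16, closes ring C of unit 2 at C3=C4 with loss of ethene and without touching C2.

Step 28
Reactants: 33 BrEC-(4β→6)-(2S)-5,7,4′-tribenzyloxyflav-3-ene
Product: 35 BrEC-(4β→6)-5,7,4′-tri-O-benzylafzelechin (unit 2 2R,3S; 2,3-trans), via C3 alkylborane 34 (not isolated)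
Conditions: BH3·THF (3 equiv), THF, 0 °C → rt; then NaOH, H2O2, H2O, 0 °C → rt
Reagents that add atoms: hydrogen peroxide, OO
Why: Hydroboration–oxidation places boron on C3 anti to the C2 aryl group and oxidation with retention gives the 2,3-trans alcohol.

Step 29
Reactants: 35 BrEC-(4β→6)-5,7,4′-tri-O-benzylafzelechin
Product: 36 BrEC-(4β→6)-(2R)-5,7,4′-tribenzyloxyflavan-3-one
Conditions: Dess–Martin periodinane (1.5 equiv), CH2Cl2, rt
Reagents that add atoms: none
Why: Dess–Martin oxidation gives the ketone under near-neutral conditions that should leave C2 untouched.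

Step 30
Reactants: 36 BrEC-(4β→6)-(2R)-5,7,4′-tribenzyloxyflavan-3-one
Product: 37 BrEC-(4β→6)-5,7,4′-tri-O-benzylepiafzelechin (unit 2 2R,3R; 2,3-cis)
Conditions: LiB(sec-Bu)3H (1.5 equiv), LiBr, THF, −78 °C; then H2O
Reagents that add atoms: none
Why: Diastereoselective reduction by the bulky borohydride from the face opposite the C2 aryl group gives the 2,3-cis alcohol.

Step 31
Reactants: 37 BrEC-(4β→6)-5,7,4′-tri-O-benzylepiafzelechin
Product: 38 BrEC-(4β→6)-3,5,7,4′-tetra-O-benzylepiafzelechin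
Conditions: NaH, BnBr, n-Bu4NI (cat.), DMF, 0 °C → rt
Reagents that add atoms: benzyl bromide, BrCc1ccccc1
Why: Williamson etherification gives the 3-benzyloxy group that will shield the α face of C4 of unit 2 in steps 32 and 34.

Step 32
Reactants: 38 BrEC-(4β→6)-3,5,7,4′-tetra-O-benzylepiafzelechin
Product: 39 BrEC-(4β→6)-3,5,7,4′-tetra-O-benzyl-4β-(2-ethoxyethoxy)epiafzelechin
Conditions: DDQ (2 equiv), 2-ethoxyethanol (5 equiv), CH2Cl2, rt
Reagents that add atoms: 2-ethoxyethanol, CCOCCO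
Why: Benzylic oxidation by DDQ at the C4 methylene of unit 2, whose axial hydrogen overlaps with ring A, whereas the single C4 hydrogen of unit 1 lies near the plane of its bromine-bearing ring A and is shielded by two aryl groups; the alcohol adds trans to the 3-benzyloxy group (4β).

Step 33
Reactants: 39 BrEC-(4β→6)-3,5,7,4′-tetra-O-benzyl-4β-(2-ethoxyethoxy)epiafzelechin
Product: 40 BrEC-(4β→6)-8-bromo-3,5,7,4′-tetra-O-benzyl-4β-(2-ethoxyethoxy)epiafzelechin
Conditions: NBS (1.05 equiv), CH2Cl2, −78 → −20 °C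
Reagents that add atoms: N-bromosuccinimide, O=C1CCC(=O)N1Br
Why: Electrophilic aromatic bromination at C8 of unit 2, the last open position flanked by O1 and O7, caps the dimer at both units so that it cannot add to its own C4 cation.

Step 34
Reactants: 40 BrEC-(4β→6)-8-bromo-3,5,7,4′-tetra-O-benzyl-4β-(2-ethoxyethoxy)epiafzelechin; 27 3,5,7,3′,4′-penta-O-benzylepicatechin-(4β→6)-8-chloro-3,5,7,3′,4′-penta-O-benzylepicatechin (1.5 equiv)
Product: 41 BrEC-(4β→6)-[8-bromo-3,5,7,4′-tetra-O-benzylepiafzelechin]-(4β→8)-[3,5,7,3′,4′-penta-O-benzylepicatechin]-(4β→6)-[8-chloro-3,5,7,3′,4′-penta-O-benzylepicatechin]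
Conditions: TMSOTf (0.5 equiv), 4 Å molecular sieves, CH2Cl2, −78 → −40 °C; Et3N quench
Reagents that add atoms: none
Why: Friedel–Crafts alkylation: the silyl triflate ionises the C4 ether of unit 2, the cation cannot be taken by its own capped dimer and adds to C8 of unit 3 in 27 (open and flanked by O1 and O7, whereas C6 lies between two benzyloxy groups and C8 of unit 4 holds chlorine) from the face opposite the 3-benzyloxy group, giving the 4β→8 bond.

Step 35
Reactants: 41 protected tetramer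
Product: 42 epicatechin-(4β→6)-epiafzelechin-(4β→8)-epicatechin-(4β→6)-epicatechin (CNP0103636.1)
Conditions: H2 (1–3 atm), Pd(OH)2/C, Et3N (4 equiv), THF–MeOH–H2O, rt
Reagents that add atoms: none
Why: Hydrogenolysis cleaves the nineteen benzyl ethers, and hydrodehalogenation removes the two bromines and the chlorine in the same operation, the amine taking up the hydrogen halides so that the acid-labile interflavan bonds should survive; no stereocentre is affected.

**Compound list** (BrEC as defined above; all SMILES are complete)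

1 | (−)-epicatechin | O[C@@H]1Cc2c(O)cc(O)cc2O[C@@H]1c3ccc(O)c(O)c3 | starting material
2 | 5,7,3′,4′-tetra-O-benzylepicatechin | O[C@@H]1Cc2c(OCc6ccccc6)cc(OCc6ccccc6)cc2O[C@@H]1c3ccc(OCc6ccccc6)c(OCc6ccccc6)c3 | intermediate
3 | 3,5,7,3′,4′-penta-O-benzylepicatechin | C(c6ccccc6)O[C@@H]1Cc2c(OCc6ccccc6)cc(OCc6ccccc6)cc2O[C@@H]1c3ccc(OCc6ccccc6)c(OCc6ccccc6)c3 | intermediate
4 | 3,5,7,3′,4′-penta-O-benzyl-4β-(2-ethoxyethoxy)epicatechin | c3c(OCc6ccccc6)cc(OCc6ccccc6)c4c3O[C@H](c3ccc(OCc6ccccc6)c(OCc6ccccc6)c3)[C@H](OCc6ccccc6)[C@H]4OCCOCC | intermediate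
5 | 8-bromo-3,5,7,3′,4′-penta-O-benzyl-4β-(2-ethoxyethoxy)epicatechin | Brc3c(OCc6ccccc6)cc(OCc6ccccc6)c4c3O[C@H](c3ccc(OCc6ccccc6)c(OCc6ccccc6)c3)[C@H](OCc6ccccc6)[C@H]4OCCOCC | intermediate
6 | phloroglucinol | Oc1cc(O)cc(O)c1 | starting material
7 | 2-(BrEC)benzene-1,3,5-triol | Brc3c(OCc6ccccc6)cc(OCc6ccccc6)c4c3O[C@H](c3ccc(OCc6ccccc6)c(OCc6ccccc6)c3)[C@H](OCc6ccccc6)[C@H]4c3c(O)cc(O)cc3O | intermediate
8 | 2-(BrEC)-5-(triisopropylsilyloxy)benzene-1,3-diol | Brc3c(OCc6ccccc6)cc(OCc6ccccc6)c4c3O[C@H](c3ccc(OCc6ccccc6)c(OCc6ccccc6)c3)[C@H](OCc6ccccc6)[C@H]4c3c(O)cc(O[Si](C(C)C)(C(C)C)C(C)C)cc3O | intermediate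
9 | 1,3-dibenzyloxy-2-(BrEC)-5-(triisopropylsilyloxy)benzene | Brc3c(OCc6ccccc6)cc(OCc6ccccc6)c4c3O[C@H](c3ccc(OCc6ccccc6)c(OCc6ccccc6)c3)[C@H](OCc6ccccc6)[C@H]4c3c(OCc6ccccc6)cc(O[Si](C(C)C)(C(C)C)C(C)C)cc3OCc6ccccc6 | intermediate
10 | 3,5-dibenzyloxy-4-(BrEC)phenol | Brc3c(OCc6ccccc6)cc(OCc6ccccc6)c4c3O[C@H](c3ccc(OCc6ccccc6)c(OCc6ccccc6)c3)[C@H](OCc6ccccc6)[C@H]4c3c(OCc6ccccc6)cc(O)cc3OCc6ccccc6 | intermediate
11 | 4,6-dibenzyloxy-5-(BrEC)-2-hydroxybenzaldehyde | Brc3c(OCc6ccccc6)cc(OCc6ccccc6)c4c3O[C@H](c3ccc(OCc6ccccc6)c(OCc6ccccc6)c3)[C@H](OCc6ccccc6)[C@H]4c3c(OCc6ccccc6)cc(O)c(C=O)c3OCc6ccccc6 | intermediate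
12 | 3,5-dibenzyloxy-4-(BrEC)-2-vinylphenol | Brc3c(OCc6ccccc6)cc(OCc6ccccc6)c4c3O[C@H](c3ccc(OCc6ccccc6)c(OCc6ccccc6)c3)[C@H](OCc6ccccc6)[C@H]4c3c(OCc6ccccc6)cc(O)c(C=C)c3OCc6ccccc6 | intermediate
13 | 3,4-dibenzyloxybenzaldehyde | O=Cc1ccc(OCc6ccccc6)c(OCc6ccccc6)c1 | starting material
14 | ethyl (E)-3-(3,4-dibenzyloxyphenyl)acrylate | CCOC(=O)/C=C/c1ccc(OCc6ccccc6)c(OCc6ccccc6)c1 | intermediate
15 | (E)-3-(3,4-dibenzyloxyphenyl)prop-2-en-1-ol | OC/C=C/c1ccc(OCc6ccccc6)c(OCc6ccccc6)c1 | intermediate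
16 | (E)-3-(3,4-dibenzyloxyphenyl)allyl methyl carbonate | COC(=O)OC/C=C/c1ccc(OCc6ccccc6)c(OCc6ccccc6)c1 | intermediate
17 | lithium 3,5-dibenzyloxy-4-(BrEC)-2-vinylphenoxide | Brc3c(OCc6ccccc6)cc(OCc6ccccc6)c4c3O[C@H](c3ccc(OCc6ccccc6)c(OCc6ccccc6)c3)[C@H](OCc6ccccc6)[C@H]4c3c(OCc6ccccc6)cc(O[Li])c(C=C)c3OCc6ccccc6 | intermediate
18 | (S)-1-(3,4-dibenzyloxyphenyl)allyl 3,5-dibenzyloxy-4-(BrEC)-2-vinylphenyl ether | Brc3c(OCc6ccccc6)cc(OCc6ccccc6)c4c3O[C@H](c3ccc(OCc6ccccc6)c(OCc6ccccc6)c3)[C@H](OCc6ccccc6)[C@H]4c3c(OCc6ccccc6)cc(O[C@H](c2ccc(OCc6ccccc6)c(OCc6ccccc6)c2)C=C)c(C=C)c3OCc6ccccc6 | intermediate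
19 | BrEC-(4β→6)-(2S)-5,7,3′,4′-tetrabenzyloxyflav-3-ene | Brc3c(OCc6ccccc6)cc(OCc6ccccc6)c4c3O[C@H](c3ccc(OCc6ccccc6)c(OCc6ccccc6)c3)[C@H](OCc6ccccc6)[C@H]4c3c(OCc6ccccc6)cc4c(c3OCc6ccccc6)C=C[C@@H](c3ccc(OCc6ccccc6)c(OCc6ccccc6)c3)O4 | intermediate
20 | C3 alkylborane (BH2 on C3, trans to the C2 aryl group) of 19 | Brc3c(OCc6ccccc6)cc(OCc6ccccc6)c4c3O[C@H](c3ccc(OCc6ccccc6)c(OCc6ccccc6)c3)[C@H](OCc6ccccc6)[C@H]4c3c(OCc6ccccc6)cc4c(c3OCc6ccccc6)C[C@H](B)[C@@H](c3ccc(OCc6ccccc6)c(OCc6ccccc6)c3)O4 | intermediate (not isolated)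
21 | BrEC-(4β→6)-5,7,3′,4′-tetra-O-benzylcatechin (2R,3S) | Brc3c(OCc6ccccc6)cc(OCc6ccccc6)c4c3O[C@H](c3ccc(OCc6ccccc6)c(OCc6ccccc6)c3)[C@H](OCc6ccccc6)[C@H]4c3c(OCc6ccccc6)cc4c(c3OCc6ccccc6)C[C@H](O)[C@@H](c3ccc(OCc6ccccc6)c(OCc6ccccc6)c3)O4 | intermediate
22 | BrEC-(4β→6)-(2R)-5,7,3′,4′-tetrabenzyloxyflavan-3-one | Brc3c(OCc6ccccc6)cc(OCc6ccccc6)c4c3O[C@H](c3ccc(OCc6ccccc6)c(OCc6ccccc6)c3)[C@H](OCc6ccccc6)[C@H]4c3c(OCc6ccccc6)cc4c(c3OCc6ccccc6)CC(=O)[C@@H](c3ccc(OCc6ccccc6)c(OCc6ccccc6)c3)O4 | intermediate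
23 | BrEC-(4β→6)-5,7,3′,4′-tetra-O-benzylepicatechin (2R,3R) | Brc3c(OCc6ccccc6)cc(OCc6ccccc6)c4c3O[C@H](c3ccc(OCc6ccccc6)c(OCc6ccccc6)c3)[C@H](OCc6ccccc6)[C@H]4c3c(OCc6ccccc6)cc4c(c3OCc6ccccc6)C[C@@H](O)[C@@H](c3ccc(OCc6ccccc6)c(OCc6ccccc6)c3)O4 | intermediate
24 | BrEC-(4β→6)-3,5,7,3′,4′-penta-O-benzylepicatechin | Brc3c(OCc6ccccc6)cc(OCc6ccccc6)c4c3O[C@H](c3ccc(OCc6ccccc6)c(OCc6ccccc6)c3)[C@H](OCc6ccccc6)[C@H]4c3c(OCc6ccccc6)cc4c(c3OCc6ccccc6)C[C@@H](OCc6ccccc6)[C@@H](c3ccc(OCc6ccccc6)c(OCc6ccccc6)c3)O4 | intermediate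
25 | BrEC-(4β→6)-8-chloro-3,5,7,3′,4′-penta-O-benzylepicatechin | Brc3c(OCc6ccccc6)cc(OCc6ccccc6)c4c3O[C@H](c3ccc(OCc6ccccc6)c(OCc6ccccc6)c3)[C@H](OCc6ccccc6)[C@H]4c3c(OCc6ccccc6)c(Cl)c4c(c3OCc6ccccc6)C[C@@H](OCc6ccccc6)[C@@H](c3ccc(OCc6ccccc6)c(OCc6ccccc6)c3)O4 | intermediate
26 | 8-lithio-3,5,7,3′,4′-penta-O-benzylepicatechin-(4β→6)-8-chloro-3,5,7,3′,4′-penta-O-benzylepicatechin | [Li]c3c(OCc6ccccc6)cc(OCc6ccccc6)c4c3O[C@H](c3ccc(OCc6ccccc6)c(OCc6ccccc6)c3)[C@H](OCc6ccccc6)[C@H]4c3c(OCc6ccccc6)c(Cl)c4c(c3OCc6ccccc6)C[C@@H](OCc6ccccc6)[C@@H](c3ccc(OCc6ccccc6)c(OCc6ccccc6)c3)O4 | intermediate (not isolated)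
27 | 3,5,7,3′,4′-penta-O-benzylepicatechin-(4β→6)-8-chloro-3,5,7,3′,4′-penta-O-benzylepicatechin | c3c(OCc6ccccc6)cc(OCc6ccccc6)c4c3O[C@H](c3ccc(OCc6ccccc6)c(OCc6ccccc6)c3)[C@H](OCc6ccccc6)[C@H]4c3c(OCc6ccccc6)c(Cl)c4c(c3OCc6ccccc6)C[C@@H](OCc6ccccc6)[C@@H](c3ccc(OCc6ccccc6)c(OCc6ccccc6)c3)O4 | intermediate
28 | 4-benzyloxybenzaldehyde | O=Cc1ccc(OCc6ccccc6)cc1 | starting material
29 | ethyl (E)-3-(4-benzyloxyphenyl)acrylate | CCOC(=O)/C=C/c1ccc(OCc6ccccc6)cc1 | intermediate
30 | (E)-3-(4-benzyloxyphenyl)prop-2-en-1-ol | OC/C=C/c1ccc(OCc6ccccc6)cc1 | intermediate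
31 | (E)-3-(4-benzyloxyphenyl)allyl methyl carbonate | COC(=O)OC/C=C/c1ccc(OCc6ccccc6)cc1 | intermediate
32 | (S)-1-(4-benzyloxyphenyl)allyl 3,5-dibenzyloxy-4-(BrEC)-2-vinylphenyl ether | Brc3c(OCc6ccccc6)cc(OCc6ccccc6)c4c3O[C@H](c3ccc(OCc6ccccc6)c(OCc6ccccc6)c3)[C@H](OCc6ccccc6)[C@H]4c3c(OCc6ccccc6)cc(O[C@H](c2ccc(OCc6ccccc6)cc2)C=C)c(C=C)c3OCc6ccccc6 | intermediate
33 | BrEC-(4β→6)-(2S)-5,7,4′-tribenzyloxyflav-3-ene | Brc3c(OCc6ccccc6)cc(OCc6ccccc6)c4c3O[C@H](c3ccc(OCc6ccccc6)c(OCc6ccccc6)c3)[C@H](OCc6ccccc6)[C@H]4c3c(OCc6ccccc6)cc4c(c3OCc6ccccc6)C=C[C@@H](c3ccc(OCc6ccccc6)cc3)O4 | intermediate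
34 | C3 alkylborane (BH2 on C3, trans to the C2 aryl group) of 33 | Brc3c(OCc6ccccc6)cc(OCc6ccccc6)c4c3O[C@H](c3ccc(OCc6ccccc6)c(OCc6ccccc6)c3)[C@H](OCc6ccccc6)[C@H]4c3c(OCc6ccccc6)cc4c(c3OCc6ccccc6)C[C@H](B)[C@@H](c3ccc(OCc6ccccc6)cc3)O4 | intermediate (not isolated)
35 | BrEC-(4β→6)-5,7,4′-tri-O-benzylafzelechin (2R,3S) | Brc3c(OCc6ccccc6)cc(OCc6ccccc6)c4c3O[C@H](c3ccc(OCc6ccccc6)c(OCc6ccccc6)c3)[C@H](OCc6ccccc6)[C@H]4c3c(OCc6ccccc6)cc4c(c3OCc6ccccc6)C[C@H](O)[C@@H](c3ccc(OCc6ccccc6)cc3)O4 | intermediate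
36 | BrEC-(4β→6)-(2R)-5,7,4′-tribenzyloxyflavan-3-one | Brc3c(OCc6ccccc6)cc(OCc6ccccc6)c4c3O[C@H](c3ccc(OCc6ccccc6)c(OCc6ccccc6)c3)[C@H](OCc6ccccc6)[C@H]4c3c(OCc6ccccc6)cc4c(c3OCc6ccccc6)CC(=O)[C@@H](c3ccc(OCc6ccccc6)cc3)O4 | intermediate
37 | BrEC-(4β→6)-5,7,4′-tri-O-benzylepiafzelechin (2R,3R) | Brc3c(OCc6ccccc6)cc(OCc6ccccc6)c4c3O[C@H](c3ccc(OCc6ccccc6)c(OCc6ccccc6)c3)[C@H](OCc6ccccc6)[C@H]4c3c(OCc6ccccc6)cc4c(c3OCc6ccccc6)C[C@@H](O)[C@@H](c3ccc(OCc6ccccc6)cc3)O4 | intermediate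
38 | BrEC-(4β→6)-3,5,7,4′-tetra-O-benzylepiafzelechin | Brc3c(OCc6ccccc6)cc(OCc6ccccc6)c4c3O[C@H](c3ccc(OCc6ccccc6)c(OCc6ccccc6)c3)[C@H](OCc6ccccc6)[C@H]4c3c(OCc6ccccc6)cc4c(c3OCc6ccccc6)C[C@@H](OCc6ccccc6)[C@@H](c3ccc(OCc6ccccc6)cc3)O4 | intermediate
39 | BrEC-(4β→6)-3,5,7,4′-tetra-O-benzyl-4β-(2-ethoxyethoxy)epiafzelechin | Brc3c(OCc6ccccc6)cc(OCc6ccccc6)c4c3O[C@H](c3ccc(OCc6ccccc6)c(OCc6ccccc6)c3)[C@H](OCc6ccccc6)[C@H]4c3c(OCc6ccccc6)cc4c(c3OCc6ccccc6)[C@H](OCCOCC)[C@@H](OCc6ccccc6)[C@@H](c3ccc(OCc6ccccc6)cc3)O4 | intermediate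
40 | BrEC-(4β→6)-8-bromo-3,5,7,4′-tetra-O-benzyl-4β-(2-ethoxyethoxy)epiafzelechin | Brc3c(OCc6ccccc6)cc(OCc6ccccc6)c4c3O[C@H](c3ccc(OCc6ccccc6)c(OCc6ccccc6)c3)[C@H](OCc6ccccc6)[C@H]4c3c(OCc6ccccc6)c(Br)c4c(c3OCc6ccccc6)[C@H](OCCOCC)[C@@H](OCc6ccccc6)[C@@H](c3ccc(OCc6ccccc6)cc3)O4 | intermediate
41 | BrEC-(4β→6)-[8-bromo-3,5,7,4′-tetra-O-benzylepiafzelechin]-(4β→8)-[3,5,7,3′,4′-penta-O-benzylepicatechin]-(4β→6)-[8-chloro-3,5,7,3′,4′-penta-O-benzylepicatechin] | Brc3c(OCc6ccccc6)cc(OCc6ccccc6)c4c3O[C@H](c3ccc(OCc6ccccc6)c(OCc6ccccc6)c3)[C@H](OCc6ccccc6)[C@H]4c3c(OCc6ccccc6)c(Br)c4c(c3OCc6ccccc6)[C@H](c5c(OCc6ccccc6)cc(OCc6ccccc6)c7c5O[C@H](c5ccc(OCc6ccccc6)c(OCc6ccccc6)c5)[C@H](OCc6ccccc6)[C@H]7c5c(OCc6ccccc6)c(Cl)c7c(c5OCc6ccccc6)C[C@@H](OCc6ccccc6)[C@@H](c5ccc(OCc6ccccc6)c(OCc6ccccc6)c5)O7)[C@@H](OCc6ccccc6)[C@@H](c3ccc(OCc6ccccc6)cc3)O4 | intermediate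
42 | epicatechin-(4β→6)-epiafzelechin-(4β→8)-epicatechin-(4β→6)-epicatechin (CNP0103636.1) | Oc1ccc([C@H]2Oc3cc(O)c([C@H]4c5c(O)cc(O)cc5O[C@H](c5ccc(O)c(O)c5)[C@@H]4O)c(O)c3[C@H](c3c(O)cc(O)c4c3O[C@H](c3ccc(O)c(O)c3)[C@H](O)[C@H]4c3c(O)cc4c(c3O)C[C@@H](O)[C@@H](c3ccc(O)c(O)c3)O4)[C@H]2O)cc1 | target

**Step count and risks**

Total: 35 steps. Longest linear sequence: 21 steps (1–10, 14, 15–22, 34, 35; the line 1–10, 14, 26–33, 34, 35 has the same length).

Steps most likely to fail: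

1. Step 15 (the same holds for its twin, step 26). The branched ether is an electron-rich benzylic allylic aryl ether; reversible ionisation by the catalyst may erode the branched-to-linear selectivity and the enantiopurity, and the hindered aryloxide may attack slowly. Fallback: the stereocentre is set before the C–O bond is made. It sets out from 13 and 17 and comes back at 18. Aldehyde 13 with CH2=CHMgBr should give racemic 1-(3,4-dibenzyloxyphenyl)prop-2-en-1-ol F1. Kinetic resolution with Candida antarctica lipase B and vinyl acetate is expected to acylate the (R) alcohol to (R)-1-(3,4-dibenzyloxyphenyl)allyl acetate F3 and leave (S)-1-(3,4-dibenzyloxyphenyl)prop-2-en-1-ol F2. ClCO2Me and pyridine convert F2 into (S)-1-(3,4-dibenzyloxyphenyl)allyl methyl carbonate F4. Substitution of F4 by aryloxide 17 with [Ir(cod)Cl]2 and the achiral ligand P(OPh)3 is a known stereoretentive, branched-selective allylic substitution and should give 18.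

2. Step 16. Ruthenium hydride species formed from the catalyst may move the double bond of the allyl aryl ether before ring closure, and the crowded styrene may react between molecules instead of within one. Fallback: the C4–C6 bond is made directly and ring C of unit 4 is taken from epicatechin. It sets out from 3 and 5 and comes back at 25. Chlorination of 3 with NCS should give 8-chloro-3,5,7,3′,4′-penta-O-benzylepicatechin F5. Friedel–Crafts coupling of F5 with 5 (TMSOTf, CH2Cl2, −78 → −20 °C) can only occur at C6 of F5 and gives 25. This coupling uses the sluggish position between two benzyloxy groups, which is why it is the fallback and not the route, and it cannot supply unit 2.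

3. Step 34. Two hindered dimers unite slowly, and long exposure to the hard Lewis acid may ionise the interflavan bonds already present and scramble them, or bring C6 of unit 3 into play. Fallback: the leaving group and the mode of activation are changed. It sets out from 40 and comes back at 41. Exchange of the C4 ether of 40 with 2,6-dimethylbenzenethiol (BF3·OEt2, CH2Cl2, −78 °C) should give BrEC-(4β→6)-8-bromo-3,5,7,4′-tetra-O-benzyl-4β-(2,6-dimethylphenylthio)epiafzelechin F6. This thioether is stable to oxophilic acids and is activated by the thiophilic salt AgBF4 (CH2Cl2, 4 Å molecular sieves, −30 → 0 °C) in the presence of 27, a known way of coupling 4-thioflavans, to give 41.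

**Further compounds**

F1 | step 15 | racemic 1-(3,4-dibenzyloxyphenyl)prop-2-en-1-ol | OC(C=C)c1ccc(OCc6ccccc6)c(OCc6ccccc6)c1
F2 | step 15 | (S)-1-(3,4-dibenzyloxyphenyl)prop-2-en-1-ol | O[C@H](c1ccc(OCc6ccccc6)c(OCc6ccccc6)c1)C=C
F3 | step 15 | (R)-1-(3,4-dibenzyloxyphenyl)allyl acetate | CC(=O)O[C@@H](c1ccc(OCc6ccccc6)c(OCc6ccccc6)c1)C=C
F4 | step 15 | (S)-1-(3,4-dibenzyloxyphenyl)allyl methyl carbonate | COC(=O)O[C@H](c1ccc(OCc6ccccc6)c(OCc6ccccc6)c1)C=C
F5 | step 16 | 8-chloro-3,5,7,3′,4′-penta-O-benzylepicatechin | Clc3c(OCc6ccccc6)cc(OCc6ccccc6)c4c3O[C@H](c3ccc(OCc6ccccc6)c(OCc6ccccc6)c3)[C@H](OCc6ccccc6)C4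
F6 | step 34 | BrEC-(4β→6)-8-bromo-3,5,7,4′-tetra-O-benzyl-4β-(2,6-dimethylphenylthio)epiafzelechin | Brc3c(OCc6ccccc6)cc(OCc6ccccc6)c4c3O[C@H](c3ccc(OCc6ccccc6)c(OCc6ccccc6)c3)[C@H](OCc6ccccc6)[C@H]4c3c(OCc6ccccc6)c(Br)c4c(c3OCc6ccccc6)[C@H](Sc5c(C)cccc5C)[C@@H](OCc6ccccc6)[C@@H](c3ccc(OCc6ccccc6)cc3)O4
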